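Everything hinges on making C7–C11 and C8–O in one event. The target holds a γ-lactone (O6–C12–C11–C7) fused trans at C6/C7 of the ten-membered ring, an oxygen on C8 that sits on the same ring face as the C7–C11 bond, and a C11 that bears C12 and the C13 methylene. A nitrone built from a pyruvate ester on O6 therefore reaches across a ring-cis C7=C8 double bond: one intramolecular (3+2) cycloaddition closes lactone and isoxazolidine and fixes C7, C8 and C11, whose methyl later gives C13 by Cope elimination. The precursor is an all-cis cyclodeca-1(10),4,7-triene (C9 OAc, C15 OTBS, C6 nitrone ester), made by ring-closing metathesis.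

Key step: step 16

Numbering: germacrane numbering throughout (ring C1–C10, lactone carbons C11–C13, ester carbon C14, hydroxymethyl carbon C15).
Assumption: (S,S)-ProPhenol is taken to give the (R)-carbinol in step 8 and the lipase in step 3 to acetylate the (R)-alcohol faster (usual size rule); if either sense proves opposite, the enantiomeric ligand is used or the acetate is carried on after methanolysis.

Step 1
Reactants: 1 prop-2-yn-1-ol (propargyl alcohol)
Product: 2 tert-butyldimethyl(prop-2-yn-1-yloxy)silane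
Conditions: TBSCl, imidazole, CH2Cl2, 0 °C to rt
Reagents that add atoms: tert-butyldimethylsilyl chloride, CC(C)(C)[Si](C)(C)Cl
Why: Standard O-silylation of a primary alcohol with a silyl chloride and imidazole; it masks the future C15 hydroxyl until the last step.

Step 2
Reactants: 2 tert-butyldimethyl(prop-2-yn-1-yloxy)silane, 3 acrolein
Product: 5 rac-6-(tert-butyldimethylsilyloxy)hex-1-en-4-yn-3-ol, via lithium acetylide 4 (not isolated)
Conditions: n-BuLi, THF, −78 °C; then acrolein, −78 °C; aq NH4Cl
Reagents that add atoms: none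
Why: Alkyne deprotonation and 1,2-addition of the lithium acetylide to the enal carbonyl at low temperature (acetylide addition); the C6 carbinol is formed racemic and is resolved in step 3.

Step 3
Reactants: 5 rac-6-(tert-butyldimethylsilyloxy)hex-1-en-4-yn-3-ol
Product: 6 (S)-6-(tert-butyldimethylsilyloxy)hex-1-en-4-yn-3-ol
Conditions: immobilised Candida antarctica lipase B, vinyl acetate, MTBE, 30 °C, run to just past half conversion; chromatography
Reagents that add atoms: none
Why: Lipase-catalysed kinetic resolution by enantioselective transesterification, which by the size rule for secondary alcohols (alkynyl arm large, vinyl medium) should acetylate the (R)-alcohol and leave the (S)-alcohol that carries the C6 configuration.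

Step 4
Reactants: 6 (S)-6-(tert-butyldimethylsilyloxy)hex-1-en-4-yn-3-ol
Product: 8 (3S,4Z)-6-(tert-butyldimethylsilyloxy)-5-iodohexa-1,4-dien-3-ol, via sodium alkenylalanate 7 (not isolated)
Conditions: NaAlH2(OCH2CH2OMe)2, THF, 0 °C; EtOAc; then I2, THF, −78 to 0 °C
Reagents that add atoms: iodine, [I][I]
Why: Hydroxyl-directed trans-hydroalumination of the propargylic alcohol places aluminium on the distal alkyne carbon C4 in a five-membered alkoxyalanate, and iodinolysis with retention gives the vinyl iodide with iodine cis to C6, which fixes the C4=C5 geometry.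

Step 5
Reactants: 8 (3S,4Z)-6-(tert-butyldimethylsilyloxy)-5-iodohexa-1,4-dien-3-ol
Product: 9 triethylsilyl ether of 8, (3S,4Z)-6-(tert-butyldimethylsilyloxy)-5-iodo-3-(triethylsilyloxy)hexa-1,4-diene
Conditions: TESCl, imidazole, DMAP (cat.), CH2Cl2, 0 °C
Reagents that add atoms: chlorotriethylsilane, CC[Si](Cl)(CC)CC
Why: O-silylation of the secondary alcohol; the labile TES group keeps O6 distinct from the C9 hydroxyl made later.

Step 6
Reactants: 9 triethylsilyl ether of 8, 10 (4-bromobut-1-yn-1-yl)trimethylsilane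
Product: 12 (3S,4E)-5-[(tert-butyldimethylsilyloxy)methyl]-3-(triethylsilyloxy)-9-(trimethylsilyl)nona-1,4-dien-8-yne, via alkylzinc bromide 11 (not isolated)
Conditions: 10, Zn dust, LiCl, THF, 50 °C; then 9, PdCl2(dppf) (5 mol %; dppf = 1,1′-bis(diphenylphosphino)ferrocene), THF, rt to 45 °C
Reagents that add atoms: none
Why: Negishi sp3–sp2 cross-coupling of a primary alkylzinc halide with an alkenyl iodide proceeds with retention, so C3 enters cis to C6 and the ring-cis C4=C5 geometry is kept.

Step 7
Reactants: 12 (3S,4E)-5-[(tert-butyldimethylsilyloxy)methyl]-3-(triethylsilyloxy)-9-(trimethylsilyl)nona-1,4-dien-8-yne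
Product: 13 (3S,4E)-5-[(tert-butyldimethylsilyloxy)methyl]-3-(triethylsilyloxy)nona-1,4-dien-8-yne
Conditions: K2CO3, MeOH, 0 °C to rt
Reagents that add atoms: none
Why: Methoxide-mediated protodesilylation of the alkynylsilane; the TES and TBS ethers are stable to these mild conditions.

Step 8
Reactants: 13 (3S,4E)-5-[(tert-butyldimethylsilyloxy)methyl]-3-(triethylsilyloxy)nona-1,4-dien-8-yne, 14 (E)-but-2-enal (crotonaldehyde)
Product: 16 (2E,4R,9E,11S)-9-[(tert-butyldimethylsilyloxy)methyl]-11-(triethylsilyloxy)trideca-2,9,12-trien-5-yn-4-ol, via alkynyl(methyl)zinc 15 (not isolated)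
Conditions: Me2Zn, (S,S)-ProPhenol (20 mol %), Ph3PO (40 mol %), toluene, 0 °C; then 14 (excess), 0–4 °C; aq NH4Cl
Reagents that add atoms: none
Why: Catalytic enantioselective alkynylation of an α,β-unsaturated aldehyde with a dinuclear zinc–ProPhenol catalyst, in which the ligand alone sets C9 far from C6, and the methyl cap on the new alkene is lost as propene in step 13.

Step 9
Reactants: 16 (2E,4R,9E,11S)-9-[(tert-butyldimethylsilyloxy)methyl]-11-(triethylsilyloxy)trideca-2,9,12-trien-5-yn-4-ol
Product: 18 (2E,4R,5E,9E,11S)-9-[(tert-butyldimethylsilyloxy)methyl]-5-iodo-11-(triethylsilyloxy)trideca-2,5,9,12-tetraen-4-ol, via C10 vinylstannane 17 (not isolated)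
Conditions: Bu3SnH, PdCl2(PPh3)2 (5 mol %), THF, 0 °C to rt; then I2, CH2Cl2, 0 °C
Reagents that add atoms: iodine, [I][I]
Why: Palladium-catalysed syn-hydrostannation of the propargylic alcohol, with tin directed to the alkyne carbon next to the free hydroxyl (C10), followed by iododestannylation with retention, puts H on C1 cis to iodine and so C2 cis to C9.

Step 10
Reactants: 18 (2E,4R,5E,9E,11S)-9-[(tert-butyldimethylsilyloxy)methyl]-5-iodo-11-(triethylsilyloxy)trideca-2,5,9,12-tetraen-4-ol
Product: 19 methyl (2E,6E,8S)-6-[(tert-butyldimethylsilyloxy)methyl]-2-[(1R,2E)-1-hydroxybut-2-en-1-yl]-8-(triethylsilyloxy)deca-2,6,9-trienoate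
Conditions: CO (1 atm), MeOH, Et3N, PdCl2(PPh3)2 (5 mol %), DMF, 50 °C
Reagents that add atoms: carbon monoxide, [C-]#[O+]; methanol, CO
Why: Palladium-catalysed methoxycarbonylation of the alkenyl iodide (oxidative addition, CO insertion, methanolysis) installs C14 with retention of the C1=C10 geometry, the free alcohol and silyl ethers being inert to zerovalent palladium.

Step 11
Reactants: 19 methyl (2E,6E,8S)-6-[(tert-butyldimethylsilyloxy)methyl]-2-[(1R,2E)-1-hydroxybut-2-en-1-yl]-8-(triethylsilyloxy)deca-2,6,9-trienoate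
Product: 20 methyl (2E,6E,8S)-2-[(1R,2E)-1-acetoxybut-2-en-1-yl]-6-[(tert-butyldimethylsilyloxy)methyl]-8-(triethylsilyloxy)deca-2,6,9-trienoate
Conditions: Ac2O, pyridine, DMAP (cat.), CH2Cl2, 0 °C
Reagents that add atoms: acetic anhydride, CC(=O)OC(C)=O
Why: DMAP-catalysed acylation of the only free hydroxyl gives the C9 acetate after the last palladium step, so the allylic acetate never meets zerovalent palladium.

Step 12
Reactants: 20 methyl (2E,6E,8S)-2-[(1R,2E)-1-acetoxybut-2-en-1-yl]-6-[(tert-butyldimethylsilyloxy)methyl]-8-(triethylsilyloxy)deca-2,6,9-trienoate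
Product: 21 methyl (2E,6E,8S)-2-[(1R,2E)-1-acetoxybut-2-en-1-yl]-6-[(tert-butyldimethylsilyloxy)methyl]-8-hydroxydeca-2,6,9-trienoate
Conditions: PPTS, MeOH–CH2Cl2, 0 °C
Reagents that add atoms: none
Why: Mild acid-catalysed methanolysis removes the secondary TES ether much faster than the primary TBS ether (selective silyl ether cleavage), freeing O6 alone.

Step 13
Reactants: 21 methyl (2E,6E,8S)-2-[(1R,2E)-1-acetoxybut-2-en-1-yl]-6-[(tert-butyldimethylsilyloxy)methyl]-8-hydroxydeca-2,6,9-trienoate
Product: 22 methyl (6S,9R)-9-acetoxy-4-[(tert-butyldimethylsilyloxy)methyl]-6-hydroxycyclodeca-1(10),4,7-triene-10-carboxylate (1(10)E,4E,7Z; all three double bonds cis within the ring)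
Conditions: second-generation Grubbs catalyst RuCl2(=CHPh)(PCy3)(H2IMes) (10 mol %), 2,6-dichloro-1,4-benzoquinone (20 mol %), CH2Cl2 (1 mM), 40 °C
Reagents that add atoms: none
Why: Ring-closing metathesis in which the alkylidene should load at the terminal vinyl group next to the free C6 hydroxyl and close onto the methyl-capped C8 olefin with loss of propene, the ring already holding two cis alkenes accepting C7=C8 only as the cis isomer.

Step 14
Reactants: 22 methyl (6S,9R)-9-acetoxy-4-[(tert-butyldimethylsilyloxy)methyl]-6-hydroxycyclodeca-1(10),4,7-triene-10-carboxylate, 23 pyruvic acid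
Product: 24 C6 pyruvate ester of 22, methyl (6S,9R)-9-acetoxy-4-[(tert-butyldimethylsilyloxy)methyl]-6-(2-oxopropanoyloxy)cyclodeca-1(10),4,7-triene-10-carboxylate
Conditions: DCC, DMAP (cat.), CH2Cl2, −20 to 0 °C
Reagents that add atoms: none
Why: Steglich esterification of the secondary allylic alcohol with freshly distilled pyruvic acid under neutral conditions, which leaves the C6 configuration and the acetate untouched.

Step 15
Reactants: 24 C6 pyruvate ester of 22, 25 N-methylhydroxylamine hydrochloride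
Product: 26 C6 pyruvate N-methylnitrone ester, methyl (6S,9R)-9-acetoxy-4-[(tert-butyldimethylsilyloxy)methyl]-6-{2-[methyl(oxido)imino]propanoyloxy}cyclodeca-1(10),4,7-triene-10-carboxylate (C=N drawn Z; either isomer is usable)
Conditions: NaHCO3, MgSO4, CH2Cl2, 0 °C to rt; filtered and used at once
Reagents that add atoms: none
Why: Condensation of an N-alkylhydroxylamine with the strongly electrophilic α-keto ester carbonyl (nitrone formation), which should outpace any conjugate or allylic attack on the hindered trisubstituted acrylate.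

Step 16
Reactants: 26 C6 pyruvate N-methylnitrone ester
Product: 27 isoxazolidine-fused lactone (6R,7S,8S,9S,11R): γ-lactone O6–C12(=O)–C11–C7 trans-fused at C6/C7, isoxazolidine C11–N(CH3)–O–C8–C7 cis-fused at C7/C8, C11 methyl, C9 OAc, C15 OTBS, 1(10)E,4E
Conditions: toluene (5 mM), BHT (cat.), 80 °C, argon
Reagents that add atoms: none
Why: Thermal intramolecular nitrone–alkene (3+2) cycloaddition, concerted and suprafacial on dipole and alkene; the closest known case is the cyclisation of α-alkoxycarbonyl nitrones held on an allylic ester. The three-atom O6–C12 tether only permits the fused mode: C11 bonds to the near carbon C7, closing the γ-lactone as a 5-exo-trig ring, while the nitrone oxygen reaches C8 and closes the isoxazolidine as the second five-membered ring of the same concerted event (no bridged regioisomer is within reach). C7 is controlled by the C6 stereocentre: the ring and allylic 1,3-strain hold H6 close to the C7=C8 plane, so O6 and its dipole lie over one π-face, anti to C5, which leaves H6 and H7 trans. C8 is fixed by suprafacial addition to the ring-cis alkene (C8–O syn to C7–C11), and C11 by the cis fusion that the lactone and isoxazolidine sharing C7–C11 must have, whichever C=N isomer of 26 reacts. The step needs site selectivity for C7=C8 over C4=C5, the other alkene allylic to O6; C4=C5 is trisubstituted and would have to accept the nitrone oxygen at fully substituted C4 beside the silyloxymethyl group, and C1=C10 is out of reach of the tether.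

Step 17
Reactants: 27 isoxazolidine-fused lactone
Product: 29 (6R,7R,8S,9S,11R)-11-(dimethylamino)-8-hydroxy lactone (C11 methyl and NMe2, C8 OH cis to C7–C11, C9 OAc, C15 OTBS), via isoxazolidinium triflate 28 (not isolated)
Conditions: MeOTf, CH2Cl2, 0 °C to rt; evaporate; then Zn dust, AcOH–THF–H2O, 0 °C; aq NaHCO3
Reagents that add atoms: methyl trifluoromethanesulfonate, COS(=O)(=O)C(F)(F)F
Why: N-alkylation of the isoxazolidine nitrogen followed by zinc reduction of the activated N–O bond (reductive isoxazolidinium cleavage) gives the tertiary amine and the C8 hydroxyl directly, under conditions too mild to touch the acrylate or the allylic acetate.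

Step 18
Reactants: 29 (6R,7R,8S,9S,11R)-11-(dimethylamino)-8-hydroxy lactone
Product: 30 (6R,7S,8S,9S,11R)-11-(dimethylamino)-8-isobutyryloxy lactone
Conditions: (i-PrCO)2O, Et3N, DMAP, CH2Cl2, 0 °C
Reagents that add atoms: isobutyric anhydride, CC(C)C(=O)OC(=O)C(C)C
Why: DMAP-catalysed acylation of the only free hydroxyl (the amine is tertiary, C9 is already acetylated), run cold with excess anhydride so that esterification outruns acetyl migration or translactonisation.

Step 19
Reactants: 30 (6R,7S,8S,9S,11R)-11-(dimethylamino)-8-isobutyryloxy lactone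
Product: 32 15-O-tert-butyldimethylsilyl ether of the target (6R,7S,8S,9S), via amine N-oxide 31 (not isolated)
Conditions: m-CPBA, NaHCO3, CH2Cl2, −20 °C; aq K2CO3 wash; then THF, 50 °C
Reagents that add atoms: none
Why: N-oxidation of the tertiary amine (faster than epoxidation of the deactivated alkenes) and Cope elimination through a syn five-membered transition state, which can only take a hydrogen from the C11 methyl because H7 is trans to nitrogen on the lactone, giving the exocyclic C11=C13 bond.

Step 20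
Reactants: 32 15-O-tert-butyldimethylsilyl ether of the target
Product: 33 CNP0242134.2 (target; 1(10)E,4E,6R,7S,8S,9S)
Conditions: HF·pyridine, pyridine, THF, 0 °C to rt
Reagents that add atoms: none
Why: Buffered fluoride-mediated cleavage of the primary silyl ether (desilylation), non-basic so that the α-methylene lactone and the three esters are not attacked.

Compound list
1 | prop-2-yn-1-ol | C#CCO | starting material
2 | tert-butyldimethyl(prop-2-yn-1-yloxy)silane | C#CCO[Si](C)(C)C(C)(C)C | intermediate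
3 | acrolein | C=CC=O | starting material
4 | [3-(tert-butyldimethylsilyloxy)prop-1-yn-1-yl]lithium | [Li]C#CCO[Si](C)(C)C(C)(C)C | intermediate
5 | rac-6-(tert-butyldimethylsilyloxy)hex-1-en-4-yn-3-ol | C=CC(O)C#CCO[Si](C)(C)C(C)(C)C | intermediate
6 | (S)-6-(tert-butyldimethylsilyloxy)hex-1-en-4-yn-3-ol | C=C[C@H](O)C#CCO[Si](C)(C)C(C)(C)C | intermediate
7 | sodium alkenylalanate (five-membered alkoxyalanate, Al on C4) | C=C[C@H]1C=C(CO[Si](C)(C)C(C)(C)C)[Al-](OCCOC)(OCCOC)O1.[Na+] | intermediate
8 | (3S,4Z)-6-(tert-butyldimethylsilyloxy)-5-iodohexa-1,4-dien-3-ol | C=C[C@H](O)/C=C(\I)CO[Si](C)(C)C(C)(C)C | intermediate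
9 | (3S,4Z)-6-(tert-butyldimethylsilyloxy)-5-iodo-3-(triethylsilyloxy)hexa-1,4-diene | C=C[C@H](O[Si](CC)(CC)CC)/C=C(\I)CO[Si](C)(C)C(C)(C)C | intermediate
10 | (4-bromobut-1-yn-1-yl)trimethylsilane | C[Si](C)(C)C#CCCBr | starting material
11 | [4-(trimethylsilyl)but-3-yn-1-yl]zinc bromide | C[Si](C)(C)C#CCC[Zn]Br | intermediate
12 | (3S,4E)-5-[(tert-butyldimethylsilyloxy)methyl]-3-(triethylsilyloxy)-9-(trimethylsilyl)nona-1,4-dien-8-yne | C=C[C@H](O[Si](CC)(CC)CC)/C=C(\CCC#C[Si](C)(C)C)CO[Si](C)(C)C(C)(C)C | intermediate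
13 | (3S,4E)-5-[(tert-butyldimethylsilyloxy)methyl]-3-(triethylsilyloxy)nona-1,4-dien-8-yne | C=C[C@H](O[Si](CC)(CC)CC)/C=C(\CCC#C)CO[Si](C)(C)C(C)(C)C | intermediate
14 | (E)-but-2-enal | C/C=C/C=O | starting material
15 | alkynyl(methyl)zinc of 13 | C=C[C@H](O[Si](CC)(CC)CC)/C=C(\CCC#C[Zn]C)CO[Si](C)(C)C(C)(C)C | intermediate
16 | (2E,4R,9E,11S)-9-[(tert-butyldimethylsilyloxy)methyl]-11-(triethylsilyloxy)trideca-2,9,12-trien-5-yn-4-ol | C=C[C@H](O[Si](CC)(CC)CC)/C=C(\CCC#C[C@H](O)/C=C/C)CO[Si](C)(C)C(C)(C)C | intermediate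
17 | (2E,4R,5E,9E,11S)-9-[(tert-butyldimethylsilyloxy)methyl]-5-(tributylstannyl)-11-(triethylsilyloxy)trideca-2,5,9,12-tetraen-4-ol | C=C[C@H](O[Si](CC)(CC)CC)/C=C(\CC/C=C(/[Sn](CCCC)(CCCC)CCCC)[C@H](O)/C=C/C)CO[Si](C)(C)C(C)(C)C | intermediate
18 | (2E,4R,5E,9E,11S)-9-[(tert-butyldimethylsilyloxy)methyl]-5-iodo-11-(triethylsilyloxy)trideca-2,5,9,12-tetraen-4-ol | C=C[C@H](O[Si](CC)(CC)CC)/C=C(\CC/C=C(/I)[C@H](O)/C=C/C)CO[Si](C)(C)C(C)(C)C | intermediate
19 | methyl (2E,6E,8S)-6-[(tert-butyldimethylsilyloxy)methyl]-2-[(1R,2E)-1-hydroxybut-2-en-1-yl]-8-(triethylsilyloxy)deca-2,6,9-trienoate | C=C[C@H](O[Si](CC)(CC)CC)/C=C(\CC/C=C(/C(=O)OC)[C@H](O)/C=C/C)CO[Si](C)(C)C(C)(C)C | intermediate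
20 | methyl (2E,6E,8S)-2-[(1R,2E)-1-acetoxybut-2-en-1-yl]-6-[(tert-butyldimethylsilyloxy)methyl]-8-(triethylsilyloxy)deca-2,6,9-trienoate | C=C[C@H](O[Si](CC)(CC)CC)/C=C(\CC/C=C(/C(=O)OC)[C@H](OC(C)=O)/C=C/C)CO[Si](C)(C)C(C)(C)C | intermediate
21 | methyl (2E,6E,8S)-2-[(1R,2E)-1-acetoxybut-2-en-1-yl]-6-[(tert-butyldimethylsilyloxy)methyl]-8-hydroxydeca-2,6,9-trienoate | C=C[C@H](O)/C=C(\CC/C=C(/C(=O)OC)[C@H](OC(C)=O)/C=C/C)CO[Si](C)(C)C(C)(C)C | intermediate
22 | methyl (6S,9R)-9-acetoxy-4-[(tert-butyldimethylsilyloxy)methyl]-6-hydroxycyclodeca-1(10),4,7-triene-10-carboxylate (1(10)E,4E,7Z) | C1/C=C(/C(=O)OC)[C@H](OC(C)=O)/C=C\[C@H](O)/C=C(/CO[Si](C)(C)C(C)(C)C)C1 | intermediate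
23 | pyruvic acid | CC(=O)C(=O)O | starting material
24 | C6 pyruvate ester of 22 (6S,9R) | C1/C=C(/C(=O)OC)[C@H](OC(C)=O)/C=C\[C@H](OC(=O)C(C)=O)/C=C(/CO[Si](C)(C)C(C)(C)C)C1 | intermediate
25 | N-methylhydroxylamine hydrochloride | CNO.Cl | starting material
26 | C6 pyruvate N-methylnitrone ester (6S,9R; cis C7=C8) | C1/C=C(/C(=O)OC)[C@H](OC(C)=O)/C=C\[C@H](OC(=O)/C(C)=[N+](/C)[O-])/C=C(/CO[Si](C)(C)C(C)(C)C)C1 | intermediate
27 | isoxazolidine-fused lactone (6R,7S,8S,9S,11R) | C1/C=C(/C(=O)OC)[C@H](OC(C)=O)[C@H]2ON(C)[C@@]3(C)C(=O)O[C@@H]([C@@H]23)/C=C(/CO[Si](C)(C)C(C)(C)C)C1 | intermediate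
28 | N,N-dimethylisoxazolidinium triflate of 27 | C1/C=C(/C(=O)OC)[C@H](OC(C)=O)[C@H]2O[N+](C)(C)[C@@]3(C)C(=O)O[C@@H]([C@@H]23)/C=C(/CO[Si](C)(C)C(C)(C)C)C1.[O-]S(=O)(=O)C(F)(F)F | intermediate
29 | (6R,7R,8S,9S,11R)-11-(dimethylamino)-8-hydroxy lactone | C1/C=C(/C(=O)OC)[C@H](OC(C)=O)[C@@H](O)[C@H]2[C@@](C)(N(C)C)C(=O)O[C@@H]2/C=C(/CO[Si](C)(C)C(C)(C)C)C1 | intermediate
30 | (6R,7S,8S,9S,11R)-11-(dimethylamino)-8-isobutyryloxy lactone | C1/C=C(/C(=O)OC)[C@H](OC(C)=O)[C@@H](OC(=O)C(C)C)[C@H]2[C@@](C)(N(C)C)C(=O)O[C@@H]2/C=C(/CO[Si](C)(C)C(C)(C)C)C1 | intermediate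
31 | amine N-oxide of 30 | C1/C=C(/C(=O)OC)[C@H](OC(C)=O)[C@@H](OC(=O)C(C)C)[C@H]2[C@@](C)([N+](C)(C)[O-])C(=O)O[C@@H]2/C=C(/CO[Si](C)(C)C(C)(C)C)C1 | intermediate
32 | 15-O-tert-butyldimethylsilyl ether of the target (6R,7S,8S,9S) | C=C1C(=O)O[C@@H]2/C=C(/CO[Si](C)(C)C(C)(C)C)CC/C=C(/C(=O)OC)[C@H](OC(C)=O)[C@@H](OC(=O)C(C)C)[C@@H]12 | intermediate
33 | CNP0242134.2 (1(10)E,4E,6R,7S,8S,9S) | C=C1C(=O)O[C@@H]2/C=C(/CO)CC/C=C(/C(=O)OC)[C@H](OC(C)=O)[C@@H](OC(=O)C(C)C)[C@@H]12 | target

Total step count: 20. Longest linear sequence: 20 steps, from 1 to 33; compounds 3, 10, 14, 23 and 25 are bought and enter in one step each.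

Steps most likely to fail

Step 16. The hindered C-methyl nitrone may add too slowly, since the ester tether must first reach its less favoured s-cis rotamer. Tautomerisation to the ene-hydroxylamine, hydrolysis, or addition to the trisubstituted C4=C5 alkene could then compete. The fallback reverses the order of events, making the dipole first and the tether last. It sets out from alcohol 22 and uses the preformed nitrone ester methyl 2-[methyl(oxido)imino]propanoate F1, prepared from methyl pyruvate and N-methylhydroxylamine hydrochloride with NaHCO3. F1 would be transesterified onto O6 with catalytic TiCl4 and 4 Å molecular sieves in 1,2-dichloroethane at rt to 50 °C. The titanium chelate of the nitrone ester activates the ester exchange and lowers the dipole LUMO, so the tethered nitrone should cyclise as soon as it forms (tandem transesterification–cycloaddition). This route comes back at 27.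

Step 13. Ring closure may lose to oligomerisation. The C8 alkylidene may also attack C4=C5 and form a seven-membered ring with loss of the C5–C7 fragment, or the catalyst may be held by the allylic alcohol. The fallback closes the ring at the ketone oxidation level and sets out from 21. MnO2 in CH2Cl2 would oxidise the bis-allylic carbinol to the cross-conjugated ketone methyl (2E,6E)-2-[(1R,2E)-1-acetoxybut-2-en-1-yl]-6-[(tert-butyldimethylsilyloxy)methyl]-8-oxodeca-2,6,9-trienoate F2. In F2 both C4=C5 and the C7 vinyl group are electron-poor, so the alkylidene must form at C8 and can only close onto the vinyl ketone. Enone ring-closing metathesis (second-generation Grubbs catalyst, CH2Cl2, 40 °C, high dilution) would give methyl (9R)-9-acetoxy-4-[(tert-butyldimethylsilyloxy)methyl]-6-oxocyclodeca-1(10),4,7-triene-10-carboxylate F3. C6 is then set again by Corey–Bakshi–Shibata 1,2-reduction with catecholborane, using the oxazaborolidine enantiomer that delivers hydride anti to the C9 acetoxy face. This route comes back at 22.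

Step 9. Tin may go in part to the distal carbon C1, which would place the ester on the wrong carbon. The fallback brings in the ester carbon with the alkene and forms the C9–C10 bond last; it sets out from vinyl iodide 9. Negishi coupling with (3-ethoxy-3-oxopropyl)zinc bromide (PdCl2(dppf), THF) would give ethyl (4E,6S)-4-[(tert-butyldimethylsilyloxy)methyl]-6-(triethylsilyloxy)octa-4,7-dienoate F4. DIBAL-H at −78 °C would give the aldehyde (4E,6S)-4-[(tert-butyldimethylsilyloxy)methyl]-6-(triethylsilyloxy)octa-4,7-dienal F5. Wittig olefination with Ph3P=C(I)CO2Me, made from Ph3P=CHCO2Me and N-iodosuccinimide, would give methyl (2Z,6E,8S)-6-[(tert-butyldimethylsilyloxy)methyl]-2-iodo-8-(triethylsilyloxy)deca-2,6,9-trienoate F6. An asymmetric Nozaki–Hiyama–Kishi coupling of F6 with (E)-but-2-enal (CrCl2, catalytic NiCl2, chiral sulfonamide ligand, THF) would then form C9–C10 with retention of the alkene geometry and ligand control of C9. This route comes back at 19.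

Further compounds
F1 | step 16 | methyl 2-[methyl(oxido)imino]propanoate | COC(=O)/C(C)=[N+](/C)[O-]
F2 | step 13 | methyl (2E,6E)-2-[(1R,2E)-1-acetoxybut-2-en-1-yl]-6-[(tert-butyldimethylsilyloxy)methyl]-8-oxodeca-2,6,9-trienoate | C=CC(=O)/C=C(\CC/C=C(/C(=O)OC)[C@H](OC(C)=O)/C=C/C)CO[Si](C)(C)C(C)(C)C
F3 | step 13 | methyl (9R)-9-acetoxy-4-[(tert-butyldimethylsilyloxy)methyl]-6-oxocyclodeca-1(10),4,7-triene-10-carboxylate | C1/C=C(/C(=O)OC)[C@H](OC(C)=O)/C=C\C(=O)/C=C(/CO[Si](C)(C)C(C)(C)C)C1
F4 | step 9 | ethyl (4E,6S)-4-[(tert-butyldimethylsilyloxy)methyl]-6-(triethylsilyloxy)octa-4,7-dienoate | C=C[C@H](O[Si](CC)(CC)CC)/C=C(\CCC(=O)OCC)CO[Si](C)(C)C(C)(C)C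
F5 | step 9 | (4E,6S)-4-[(tert-butyldimethylsilyloxy)methyl]-6-(triethylsilyloxy)octa-4,7-dienal | C=C[C@H](O[Si](CC)(CC)CC)/C=C(\CCC=O)CO[Si](C)(C)C(C)(C)C
F6 | step 9 | methyl (2Z,6E,8S)-6-[(tert-butyldimethylsilyloxy)methyl]-2-iodo-8-(triethylsilyloxy)deca-2,6,9-trienoate | C=C[C@H](O[Si](CC)(CC)CC)/C=C(\CC/C=C(\I)C(=O)OC)CO[Si](C)(C)C(C)(C)C
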